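**Retrosynthetic overview**

1. The route rests on the 4-alkylfuran-2(5H)-one ring (ring O, OCH2 carbon C20, β-carbon C17, α-CH C18, carbonyl C19), whose C17 carries the last chain methylene C16. It is cut at C16–C17, C18–C19 and O–C19 into a C16 homoallylic Grignard reagent, propargyl alcohol (C20, C17, C18) and carbon dioxide (C19).
2. The Grignard reagent comes from the homoallylic bromide. Each E-trisubstituted alkene is made by zirconium-catalysed methylalumination of a terminal alkyne followed by opening of ethylene oxide, and each alkyne comes from a primary iodide and lithium acetylide.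
3. The (S)-2-(2,2-dimethyl-6-methylidenecyclohexyl)ethyl unit comes from 3-methylcyclohex-2-en-1-one by conjugate methylation, enolate alkylation with ethyl bromoacetate and Wittig methylenation. The single enantiomer is secured by separating oxazolidinone imide diastereomers.
4. Ring order: the cyclohexane is present from the first step; the butenolide is closed in the last step.

Key step: step 15

Assumption: the two diastereomeric imides of step 5 are taken to be separable on silica gel or by crystallisation; the (1S) isomer is to be identified by X-ray diffraction against the fixed (4S) centre of the auxiliary.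

**Route**

Step 1
Reactants: 1 3-methylcyclohex-2-en-1-one
Product: 2 [(3,3-dimethylcyclohex-1-en-1-yl)oxy]trimethylsilane
Conditions: MeMgBr, CuBr·SMe2 (5 mol%), TMSCl, HMPA (or DMPU), THF, −78 → −40 °C; Et3N, pentane work-up
Reagents that add atoms: methylmagnesium bromide, C[Mg]Br; chlorotrimethylsilane, C[Si](C)(C)Cl
Why: Copper-catalysed 1,4-addition of the methyl Grignard reagent to the β-methyl enone, accelerated by TMSCl, should build the gem-dimethyl carbon and trap the enolate regiospecifically as the silyl enol ether whose double bond points towards that carbon; no stereocentre is formed.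

Step 2
Reactants: 2 [(3,3-dimethylcyclohex-1-en-1-yl)oxy]trimethylsilane; 3 ethyl bromoacetate
Product: 5 ethyl 2-(2,2-dimethyl-6-oxocyclohexyl)acetate (racemic), via lithium enolate 4 (not isolated)
Conditions: MeLi (1.0 equiv), THF, 0 °C → rt; then 3, DMPU, −78 → 0 °C
Reagents that add atoms: none
Why: Cleavage of the silyl enol ether with MeLi should release the lithium enolate without loss of regiochemistry, and SN2 enolate alkylation with the activated α-bromo ester should form the C–C bond next to the quaternary carbon; the new stereocentre forms without control, so the product is the racemate, as intended at this stage.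

Step 3
Reactants: 5 ethyl 2-(2,2-dimethyl-6-oxocyclohexyl)acetate (racemic)
Product: 6 ethyl 2-(2,2-dimethyl-6-methylidenecyclohexyl)acetate (racemic)
Conditions: Ph3PCH3Br, n-BuLi, THF, 0 °C; then 5, 0 °C → reflux
Reagents that add atoms: methyltriphenylphosphonium bromide, C[P+](c1ccccc1)(c1ccccc1)c1ccccc1.[Br-]
Why: Wittig methylenation should convert the ketone, and not the less electrophilic ester, into the exocyclic 1,1-disubstituted alkene; epimerisation at the α-carbon is without consequence in a racemate.

Step 4
Reactants: 6 ethyl 2-(2,2-dimethyl-6-methylidenecyclohexyl)acetate (racemic)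
Product: 7 2-(2,2-dimethyl-6-methylidenecyclohexyl)acetic acid (racemic)
Conditions: LiOH·H2O, THF/MeOH/H2O, 40 °C; cold 1 M HCl to pH 3
Reagents that add atoms: lithium hydroxide, [Li+].[OH-]
Why: Saponification of the unhindered ethyl ester should proceed cleanly, since the exocyclic alkene is stable to base and to a brief cold acidification.

Step 5
Reactants: 7 2-(2,2-dimethyl-6-methylidenecyclohexyl)acetic acid (racemic); 8 (4S)-4-benzyl-1,3-oxazolidin-2-one
Product: 10 (4S)-4-benzyl-3-{[(1S)-2,2-dimethyl-6-methylidenecyclohexyl]acetyl}-1,3-oxazolidin-2-one, via mixed pivalic anhydride 9 (not isolated)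
Conditions: PivCl, Et3N, THF, −20 °C; then 8, LiCl, −20 °C → rt; silica gel chromatography, then crystallisation
Reagents that add atoms: none
Why: N-acylation of the oxazolidinone through the mixed anhydride should give two imides that differ only at the β-carbon, the same relationship as in the routinely separated products of auxiliary-controlled conjugate additions; the ring stereocentre is not created here but selected by separation of diastereomers.

Step 6
Reactants: 10 (4S)-4-benzyl-3-{[(1S)-2,2-dimethyl-6-methylidenecyclohexyl]acetyl}-1,3-oxazolidin-2-one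
Product: 11 2-[(1S)-2,2-dimethyl-6-methylidenecyclohexyl]ethan-1-ol
Conditions: LiBH4, H2O (1 equiv), Et2O, 0 °C → rt
Reagents that add atoms: none
Why: Reductive cleavage of the exocyclic imide carbonyl with lithium borohydride should give the primary alcohol and return the auxiliary; the stereocentre is two bonds from the reacting carbon and is not touched.

Step 7
Reactants: 11 2-[(1S)-2,2-dimethyl-6-methylidenecyclohexyl]ethan-1-ol
Product: 12 (2S)-2-(2-iodoethyl)-1,1-dimethyl-3-methylidenecyclohexane
Conditions: I2, PPh3, imidazole, CH2Cl2, 0 °C → rt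
Reagents that add atoms: iodine, II
Why: Appel-type iodination should replace the primary hydroxyl by SN2 under neutral conditions that do not isomerise the exocyclic alkene.

Step 8
Reactants: 12 (2S)-2-(2-iodoethyl)-1,1-dimethyl-3-methylidenecyclohexane; 13 lithium acetylide–ethylenediamine complex
Product: 14 (2S)-2-(but-3-yn-1-yl)-1,1-dimethyl-3-methylidenecyclohexane
Conditions: 13 (2 equiv), DMSO, 15 °C → rt
Reagents that add atoms: none
Why: SN2 alkylation of lithium acetylide in DMSO with an unbranched primary iodide should give the terminal alkyne directly.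

Step 9
Reactants: 14 (2S)-2-(but-3-yn-1-yl)-1,1-dimethyl-3-methylidenecyclohexane; 15 ethylene oxide
Product: 18 (3E)-6-[(1S)-2,2-dimethyl-6-methylidenecyclohexyl]-4-methylhex-3-en-1-ol, via alkenylalane 16 (not isolated), via lithium alanate 17 (not isolated)
Conditions: AlMe3 (2 equiv), Cp2ZrCl2 (0.25 equiv), CH2Cl2, rt; volatiles removed in vacuo; n-BuLi, hexane–THF, 0 °C; 15 (excess), 0 °C → rt; aq. Rochelle salt
Reagents that add atoms: trimethylaluminium, C[Al](C)C
Why: Negishi zirconium-catalysed methylalumination adds methyl and aluminium syn across the terminal alkyne with aluminium on the terminal carbon, which fixes the E geometry, and the alanate formed with n-BuLi should open ethylene oxide with retention of that geometry; the 1,1-disubstituted ring alkene does not carbometallate under these conditions.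

Step 10
Reactants: 18 (3E)-6-[(1S)-2,2-dimethyl-6-methylidenecyclohexyl]-4-methylhex-3-en-1-ol
Product: 19 (2S)-2-[(3E)-6-iodo-3-methylhex-3-en-1-yl]-1,1-dimethyl-3-methylidenecyclohexane
Conditions: I2, PPh3, imidazole, CH2Cl2, 0 °C
Reagents that add atoms: iodine, II
Why: Appel-type iodination of the primary homoallylic alcohol is an SN2 process under neutral conditions and should leave both alkenes in place.

Step 11
Reactants: 19 (2S)-2-[(3E)-6-iodo-3-methylhex-3-en-1-yl]-1,1-dimethyl-3-methylidenecyclohexane; 13 lithium acetylide–ethylenediamine complex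
Product: 20 (2S)-1,1-dimethyl-3-methylidene-2-[(3E)-3-methyloct-3-en-7-yn-1-yl]cyclohexane
Conditions: 13 (2 equiv), DMSO, 10 °C → rt
Reagents that add atoms: none
Why: Acetylide SN2 alkylation of primary homoallylic halides in DMSO is established for homoprenyl-type halides, and the low temperature should hold back E2 elimination to the diene.

Step 12
Reactants: 20 (2S)-1,1-dimethyl-3-methylidene-2-[(3E)-3-methyloct-3-en-7-yn-1-yl]cyclohexane; 15 ethylene oxide
Product: 23 (3E,7E)-10-[(1S)-2,2-dimethyl-6-methylidenecyclohexyl]-4,8-dimethyldeca-3,7-dien-1-ol, via alkenylalane 21 (not isolated), via lithium alanate 22 (not isolated)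
Conditions: AlMe3 (2 equiv), Cp2ZrCl2 (0.25 equiv), CH2Cl2, rt; volatiles removed in vacuo; n-BuLi, hexane–THF, 0 °C; 15 (excess), 0 °C → rt; aq. Rochelle salt
Reagents that add atoms: trimethylaluminium, C[Al](C)C
Why: A second Negishi methylalumination with ethylene oxide trapping of the alanate should set the second E-trisubstituted alkene by syn addition, the existing tri- and 1,1-disubstituted alkenes being inert.

Step 13
Reactants: 23 (3E,7E)-10-[(1S)-2,2-dimethyl-6-methylidenecyclohexyl]-4,8-dimethyldeca-3,7-dien-1-ol
Product: 24 (2S)-2-[(3E,7E)-10-bromo-3,7-dimethyldeca-3,7-dien-1-yl]-1,1-dimethyl-3-methylidenecyclohexane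
Conditions: CBr4, PPh3, CH2Cl2, 0 °C
Reagents that add atoms: tetrabromomethane, BrC(Br)(Br)Br
Why: Appel bromination should convert the primary alcohol into the bromide by SN2 without acid, so that neither alkene migrates.

Step 14
Reactants: 24 (2S)-2-[(3E,7E)-10-bromo-3,7-dimethyldeca-3,7-dien-1-yl]-1,1-dimethyl-3-methylidenecyclohexane
Product: 25 [(3E,7E)-10-[(1S)-2,2-dimethyl-6-methylidenecyclohexyl]-4,8-dimethyldeca-3,7-dien-1-yl]magnesium bromide (titrated solution)
Conditions: Mg turnings (activated with 1,2-dibromoethane), Et2O, rt → 35 °C; used at once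
Reagents that add atoms: magnesium, [Mg]
Why: Magnesium insertion into a primary alkyl bromide gives the Grignard reagent; loss of alkene geometry through the cyclopropylcarbinyl form would require a tertiary organomagnesium and should be slow if the solution is used at once.

Step 15
Reactants: 25 [(3E,7E)-10-[(1S)-2,2-dimethyl-6-methylidenecyclohexyl]-4,8-dimethyldeca-3,7-dien-1-yl]magnesium bromide; 26 propargyl alcohol; 27 carbon dioxide
Product: 32 4-[(3E,7E)-10-[(1S)-2,2-dimethyl-6-methylidenecyclohexyl]-4,8-dimethyldeca-3,7-dien-1-yl]furan-2(5H)-one (target), via magnesium propargyl alkoxide 28 (not isolated), via oxamagnesacycle 29 (not isolated), via magnesium carboxylate 30 (not isolated), via hydroxy acid 31 (not isolated)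
Conditions: 26 (1.3 equiv), EtMgBr (1.0 equiv to 26), Et2O–THF, −20 → 0 °C; CuI (10 mol%), 25 (1.0 equiv), −10 °C → rt; 27 (dry gas), −20 °C → rt; 2 M HCl, rt
Reagents that add atoms: none
Why: Propargyl alcohol is first turned into its bromomagnesium alkoxide with one equivalent of EtMgBr so that none of 25 is spent on the O–H; under CuI catalysis the alkyl group of 25 then adds to the internal alkyne carbon (C16–C17) while magnesium ends on the terminal carbon C18 on the opposite face, giving the five-membered oxamagnesacycle. Carbon dioxide inserts into the C18–Mg bond with retention (C18–C19) to give the Z-configured magnesium carboxylate, and acidification frees the hydroxy acid, whose hydroxyl attacks the carboxyl carbon in a 5-exo-trig acyl substitution (O–C19) with loss of water to close the furanone ring. The closest known reaction type is the copper-catalysed anti-carbomagnesiation of propargylic alcohols with electrophilic trapping of the cyclic alkenylmagnesium, which with carbon dioxide gives 4-substituted furan-2(5H)-ones. No stereocentre is formed; the ring stereocentre is remote and the unactivated alkenes of the chain do not react with the organocopper species. The step needs regioselectivity (chain on C17, not C18) and anti addition (C19 cis to C20), and both follow from chelation by the propargylic alkoxide, because only the anti adduct with magnesium on the terminal carbon can close the O–Mg–C ring.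

**Compound list**

1 | 3-methylcyclohex-2-en-1-one | CC1=CC(=O)CCC1 | starting material
2 | [(3,3-dimethylcyclohex-1-en-1-yl)oxy]trimethylsilane | CC1(C)CCCC(O[Si](C)(C)C)=C1 | intermediate
3 | ethyl bromoacetate | CCOC(=O)CBr | starting material
4 | lithium 3,3-dimethylcyclohex-1-en-1-olate | [Li+].[O-]C1=CC(C)(C)CCC1 | intermediate
5 | ethyl 2-(2,2-dimethyl-6-oxocyclohexyl)acetate (racemic) | CCOC(=O)CC1C(=O)CCCC1(C)C | intermediate
6 | ethyl 2-(2,2-dimethyl-6-methylidenecyclohexyl)acetate (racemic) | C=C1CCCC(C)(C)C1CC(=O)OCC | intermediate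
7 | 2-(2,2-dimethyl-6-methylidenecyclohexyl)acetic acid (racemic) | C=C1CCCC(C)(C)C1CC(=O)O | intermediate
8 | (4S)-4-benzyl-1,3-oxazolidin-2-one | O=C1N[C@@H](Cc2ccccc2)CO1 | starting material
9 | 2-(2,2-dimethyl-6-methylidenecyclohexyl)acetic pivalic anhydride (racemic) | C=C1CCCC(C)(C)C1CC(=O)OC(=O)C(C)(C)C | intermediate
10 | (4S)-4-benzyl-3-{[(1S)-2,2-dimethyl-6-methylidenecyclohexyl]acetyl}-1,3-oxazolidin-2-one | C=C1CCCC(C)(C)[C@@H]1CC(=O)N1[C@@H](Cc2ccccc2)COC1=O | intermediate
11 | 2-[(1S)-2,2-dimethyl-6-methylidenecyclohexyl]ethan-1-ol | C=C1CCCC(C)(C)[C@@H]1CCO | intermediate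
12 | (2S)-2-(2-iodoethyl)-1,1-dimethyl-3-methylidenecyclohexane | C=C1CCCC(C)(C)[C@@H]1CCI | intermediate
13 | lithium acetylide–ethylenediamine complex | [Li+].[C-]#C.NCCN | starting material
14 | (2S)-2-(but-3-yn-1-yl)-1,1-dimethyl-3-methylidenecyclohexane | C=C1CCCC(C)(C)[C@@H]1CCC#C | intermediate
15 | ethylene oxide | C1CO1 | starting material
16 | [(1E)-4-[(1S)-2,2-dimethyl-6-methylidenecyclohexyl]-2-methylbut-1-en-1-yl]dimethylalumane | C=C1CCCC(C)(C)[C@@H]1CC/C(C)=C/[Al](C)C | intermediate
17 | lithium butyl[(1E)-4-[(1S)-2,2-dimethyl-6-methylidenecyclohexyl]-2-methylbut-1-en-1-yl]dimethylaluminate | C=C1CCCC(C)(C)[C@@H]1CC/C(C)=C/[Al-](C)(C)CCCC.[Li+] | intermediate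
18 | (3E)-6-[(1S)-2,2-dimethyl-6-methylidenecyclohexyl]-4-methylhex-3-en-1-ol | C=C1CCCC(C)(C)[C@@H]1CC/C(C)=C/CCO | intermediate
19 | (2S)-2-[(3E)-6-iodo-3-methylhex-3-en-1-yl]-1,1-dimethyl-3-methylidenecyclohexane | C=C1CCCC(C)(C)[C@@H]1CC/C(C)=C/CCI | intermediate
20 | (2S)-1,1-dimethyl-3-methylidene-2-[(3E)-3-methyloct-3-en-7-yn-1-yl]cyclohexane | C=C1CCCC(C)(C)[C@@H]1CC/C(C)=C/CCC#C | intermediate
21 | [(1E,5E)-8-[(1S)-2,2-dimethyl-6-methylidenecyclohexyl]-2,6-dimethylocta-1,5-dien-1-yl]dimethylalumane | C=C1CCCC(C)(C)[C@@H]1CC/C(C)=C/CC/C(C)=C/[Al](C)C | intermediate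
22 | lithium butyl[(1E,5E)-8-[(1S)-2,2-dimethyl-6-methylidenecyclohexyl]-2,6-dimethylocta-1,5-dien-1-yl]dimethylaluminate | C=C1CCCC(C)(C)[C@@H]1CC/C(C)=C/CC/C(C)=C/[Al-](C)(C)CCCC.[Li+] | intermediate
23 | (3E,7E)-10-[(1S)-2,2-dimethyl-6-methylidenecyclohexyl]-4,8-dimethyldeca-3,7-dien-1-ol | C=C1CCCC(C)(C)[C@@H]1CC/C(C)=C/CC/C(C)=C/CCO | intermediate
24 | (2S)-2-[(3E,7E)-10-bromo-3,7-dimethyldeca-3,7-dien-1-yl]-1,1-dimethyl-3-methylidenecyclohexane | C=C1CCCC(C)(C)[C@@H]1CC/C(C)=C/CC/C(C)=C/CCBr | intermediate
25 | [(3E,7E)-10-[(1S)-2,2-dimethyl-6-methylidenecyclohexyl]-4,8-dimethyldeca-3,7-dien-1-yl]magnesium bromide | C=C1CCCC(C)(C)[C@@H]1CC/C(C)=C/CC/C(C)=C/CC[Mg]Br | intermediate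
26 | propargyl alcohol (prop-2-yn-1-ol) | C#CCO | starting material
27 | carbon dioxide | O=C=O | starting material
28 | bromomagnesium prop-2-yn-1-olate | C#CCO[Mg]Br | intermediate
29 | 4-[(3E,7E)-10-[(1S)-2,2-dimethyl-6-methylidenecyclohexyl]-4,8-dimethyldeca-3,7-dien-1-yl]-2,5-dihydro-1,2-oxamagnesole (drawn as the solvent-free monomer) | C=C1CCCC(C)(C)[C@@H]1CC/C(C)=C/CC/C(C)=C/CCC1=C[Mg]OC1 | intermediate
30 | magnesium (2Z,6E,10E)-13-[(1S)-2,2-dimethyl-6-methylidenecyclohexyl]-7,11-dimethyl-3-(oxidomethyl)trideca-2,6,10-trienoate (drawn as the cyclic chelate) | C=C1CCCC(C)(C)[C@@H]1CC/C(C)=C/CC/C(C)=C/CCC1=CC(=O)O[Mg]OC1 | intermediate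
31 | (2Z,6E,10E)-13-[(1S)-2,2-dimethyl-6-methylidenecyclohexyl]-3-(hydroxymethyl)-7,11-dimethyltrideca-2,6,10-trienoic acid | C=C1CCCC(C)(C)[C@@H]1CC/C(C)=C/CC/C(C)=C/CC/C(CO)=C/C(=O)O | intermediate
32 | 4-[(3E,7E)-10-[(1S)-2,2-dimethyl-6-methylidenecyclohexyl]-4,8-dimethyldeca-3,7-dien-1-yl]furan-2(5H)-one | C=C1CCCC(C)(C)[C@@H]1CC/C(C)=C/CC/C(C)=C/CCC1=CC(=O)OC1 | target

**Step count**

Total steps: 15. Longest linear sequence: 15 steps, from 3-methylcyclohex-2-en-1-one to the target.

**Steps most likely to fail**

Step 15. The acetylenic C–H of the magnesium propargyl alkoxide may protonate the chain Grignard reagent faster than the copper-catalysed addition takes place, and carbomagnesiation or carboxylation may stop short of completion, so that the valuable C21 fragment is lost as hydrocarbon or as the uncarboxylated allylic alcohol. The fallback sets out from Grignard reagent 25 and comes back at target 32. Transmetallation with ZnBr2 in THF should give [(3E,7E)-10-[(1S)-2,2-dimethyl-6-methylidenecyclohexyl]-4,8-dimethyldeca-3,7-dien-1-yl]zinc bromide F1. F1 is then joined to commercial 4-bromofuran-2(5H)-one by Negishi coupling (PdCl2(dppf), THF, rt). The lactone ring is thus bought ready-made, and C16–C17 is formed by cross-coupling and not by carbometallation.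

Step 5. The two imides may not differ enough in chromatographic mobility or in solubility, so that the diastereomers are not obtained pure. The fallback sets out from racemic ester 6 and comes back at alcohol 11, bypassing steps 4 to 6. Preparative supercritical-fluid chromatography on a polysaccharide chiral stationary phase should separate the enantiomers directly and give ethyl 2-[(1S)-2,2-dimethyl-6-methylidenecyclohexyl]acetate F2. Reduction of F2 with LiAlH4 in Et2O at 0 °C gives 11. The configuration is then assigned by correlation of 11 with the sample from the imide route, or by vibrational circular dichroism.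

Step 2. C-alkylation at the enolate carbon next to the quaternary centre may be slow, and proton exchange between product and enolate may then lead to over-alkylation and loss of regiochemistry. The fallback sets out from silyl enol ether 2 and comes back at racemic ester 6, bypassing steps 2 and 3. MeLi gives enolate 4, which is trapped with N-phenyltriflimide as 3,3-dimethylcyclohex-1-en-1-yl trifluoromethanesulfonate F3. Palladium-catalysed methoxycarbonylation (Pd(OAc)2, dppp, CO, MeOH, Et3N, DMF) should give methyl 3,3-dimethylcyclohex-1-ene-1-carboxylate F4, and DIBAL-H reduction gives (3,3-dimethylcyclohex-1-en-1-yl)methanol F5. Heating F5 with triethyl orthoacetate and catalytic propionic acid at 140 °C forms the ketene acetal (3,3-dimethylcyclohex-1-en-1-yl)methyl 1-ethoxyvinyl ether F6. F6 should undergo Johnson–Claisen rearrangement to 6, which places the acetate chain on the hindered ring carbon intramolecularly and creates the exocyclic methylene at the same time.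

**Further compounds**

F1 | step 15 | [(3E,7E)-10-[(1S)-2,2-dimethyl-6-methylidenecyclohexyl]-4,8-dimethyldeca-3,7-dien-1-yl]zinc bromide | C=C1CCCC(C)(C)[C@@H]1CC/C(C)=C/CC/C(C)=C/CC[Zn]Br
F2 | step 5 | ethyl 2-[(1S)-2,2-dimethyl-6-methylidenecyclohexyl]acetate | C=C1CCCC(C)(C)[C@@H]1CC(=O)OCC
F3 | step 2 | 3,3-dimethylcyclohex-1-en-1-yl trifluoromethanesulfonate | CC1(C)CCCC(OS(=O)(=O)C(F)(F)F)=C1
F4 | step 2 | methyl 3,3-dimethylcyclohex-1-ene-1-carboxylate | COC(=O)C1=CC(C)(C)CCC1
F5 | step 2 | (3,3-dimethylcyclohex-1-en-1-yl)methanol | OCC1=CC(C)(C)CCC1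
F6 | step 2 | (3,3-dimethylcyclohex-1-en-1-yl)methyl 1-ethoxyvinyl ether | C=C(OCC)OCC1=CC(C)(C)CCC1
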